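**Plan**

1. Retrosynthesis: cut the two O–Si bonds (final desilylation), then the ring B aryl–vinyl bond of the stilbene (Heck; ring D comes last), then one O–CH3 bond of the 2,6-dimethoxyphenyl ring B, which exposes an ortho-phenol. Joining that phenol oxygen to the chain carbon that carries ring C turns the 1,3-diarylpropane into a 2,4-diarylchroman. Retro-[4+2] of the chroman cuts the benzhydryl C–CH2 bond and the O–C2 bond, giving an o-quinone methide (rings A + B) and a styrene (ring C).
2. Enabling feature: the stereogenic benzhydryl carbon lies ortho to an oxygen of ring B and 1,3 to the benzylic carbon of the 2,4-dioxygenated ring C. The target is therefore a ring-opened, O-methylated 4-arylflavan: the ortho C–O/benzhydryl carbon pair is a latent 1-oxadiene and the CH2–CH2 unit a latent vinyl group.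
3. Forward: ring B aldehyde is desymmetrised (mono-demethylation), ring A is added (Grignard), and the ring C styrene is made (silylation, Wittig). The asymmetric oxa-[4+2] joins the two fragments and closes a temporary pyran ring. Ionic hydrogenation opens it again, O-methylation restores the 2,6-dimethoxy pattern, a Heck reaction adds ring D after the acid-mediated steps, and desilylation ends the route.
4. Stereochemistry: the single stereocentre of the target is set in the cycloaddition by a chiral Brønsted acid (face selection at the methide carbon). The second chroman centre is temporary and is erased on ring opening. The E-alkene comes from the Heck reaction.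

Key step: step 5

Assumption: the (R)-catalyst is taken to give the (4S)-chroman, and the antipodal catalyst is used if the sense of induction proves opposite; 9 is drawn as the 2,4-cis isomer expected from endo approach, and its C2 configuration is immaterial because step 6 removes that centre.

**Route**

Step 1
Reactants: 1 4-bromo-2,6-dimethoxybenzaldehyde
Product: 2 4-bromo-2-hydroxy-6-methoxybenzaldehyde
Conditions: BCl3 (1.2 equiv), CH2Cl2, −78 °C to 0 °C; then H2O
Reagents that add atoms: none
Why: Chelation-controlled Lewis acid ether cleavage: BCl3 bound to the aldehyde oxygen should cleave only one ortho O–CH3 bond, and the resulting six-membered aryloxyboron chelate resists a second cleavage, which differentiates the two ortho oxygens of ring B.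

Step 2
Reactants: 2 4-bromo-2-hydroxy-6-methoxybenzaldehyde; 3 (4-methoxyphenyl)magnesium bromide
Product: 4 rac-5-bromo-2-[hydroxy(4-methoxyphenyl)methyl]-3-methoxyphenol
Conditions: 3 (2.5 equiv), THF, 0 °C to rt; then sat. aq. NH4Cl, 0 °C; used without chromatography
Reagents that add atoms: none
Why: Grignard addition to an aldehyde, in which the first equivalent deprotonates the phenol and the second adds to the carbonyl group, while the aryl bromide is inert to an aryl Grignard reagent at this temperature; the racemic carbinol centre is of no consequence because step 5 planarises it.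

Step 3
Reactants: 5 4-hydroxy-2-methoxybenzaldehyde
Product: 6 2-methoxy-4-[(triisopropylsilyl)oxy]benzaldehyde
Conditions: TIPSCl, imidazole, DMF, rt
Reagents that add atoms: chlorotriisopropylsilane, CC(C)[Si](Cl)(C(C)C)C(C)C
Why: Standard phenol silylation; the hindered TIPS ether is chosen because it should survive the Wittig base, the Brønsted acids of steps 5 and 6 and the carbonate of step 7.

Step 4
Reactants: 6 2-methoxy-4-[(triisopropylsilyl)oxy]benzaldehyde
Product: 7 (4-ethenyl-3-methoxyphenoxy)triisopropylsilane
Conditions: Ph3PCH3Br, KOtBu, THF, 0 °C to rt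
Reagents that add atoms: methyltriphenylphosphonium bromide, C[P+](c1ccccc1)(c1ccccc1)c1ccccc1.[Br-]
Why: Wittig methylenation of an aromatic aldehyde with the preformed non-stabilised ylide should give the electron-rich styrene without touching the aryl silyl ether.

Step 5
Reactants: 4 rac-5-bromo-2-[hydroxy(4-methoxyphenyl)methyl]-3-methoxyphenol; 7 (4-ethenyl-3-methoxyphenoxy)triisopropylsilane
Product: 9 (2R,4S)-7-bromo-5-methoxy-4-(4-methoxyphenyl)-2-{2-methoxy-4-[(triisopropylsilyl)oxy]phenyl}-3,4-dihydro-2H-chromene, via o-quinone methide 8 (not isolated)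
Conditions: 7 (1.5 equiv), (R)-3,3'-bis(2,4,6-triisopropylphenyl)-H8-BINOL N-triflylphosphoramide (5 mol%), CH2Cl2, −20 °C
Reagents that add atoms: none
Why: The acid dehydrates 4 to o-quinone methide 8, a 1-oxadiene (O=C–C=CH–Ar) that stays hydrogen-bonded or ion-paired to the chiral phosphoramide; the terminal CH2 of the electron-rich styrene 7 attacks the methide carbon, which forms the fragment-joining C–C bond, and the quinone oxygen closes onto the developing benzylic carbon. The closest known reaction type is the chiral Brønsted acid-catalysed inverse-electron-demand oxa-[4+2] cycloaddition of in situ generated o-quinone methides with styrenes. The dihydropyran ring of the chroman closes in a concerted but highly asynchronous [4+2] mode (C–C bond formation ahead of six-membered C–O closure onto the benzylic carbon), which rearomatises ring B. The C4 stereocentre, the only one that reaches the target, is controlled by the catalyst, whose chiral anion bound at the quinone oxygen should shield one face of the planar methide carbon; the C2 centre should follow from endo approach (2,4-cis) and is erased in step 6, so diastereoselectivity is not required. The step needs regioselectivity (CH2 terminus to the methide carbon), which the matched polarisation of the partners secures, because the 2-methoxy-4-silyloxyphenyl ring stabilises positive charge at the benzylic carbon of the styrene. It also needs chemoselectivity for cycloaddition over acid-induced styrene oligomerisation or ring alkylation, which the easy ionisation of the donor-substituted benzhydrol at low temperature and low acid loading should secure.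

Step 6
Reactants: 9 (2R,4S)-7-bromo-5-methoxy-4-(4-methoxyphenyl)-2-{2-methoxy-4-[(triisopropylsilyl)oxy]phenyl}-3,4-dihydro-2H-chromene
Product: 10 5-bromo-3-methoxy-2-[(1S)-1-(4-methoxyphenyl)-3-{2-methoxy-4-[(triisopropylsilyl)oxy]phenyl}propyl]phenol
Conditions: Et3SiH (5 equiv), TFA (5 equiv), CH2Cl2, −20 °C to 0 °C
Reagents that add atoms: none
Why: Ionic hydrogenation of a benzylic ether: the C2–O bond is a 2,4-dioxygenated benzyl aryl ether that should ionise under mild acid, and the silane reduces the cation, which removes the temporary ring and the C2 centre and leaves the C4 centre untouched, since it carries no leaving group.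

Step 7
Reactants: 10 5-bromo-3-methoxy-2-[(1S)-1-(4-methoxyphenyl)-3-{2-methoxy-4-[(triisopropylsilyl)oxy]phenyl}propyl]phenol
Product: 11 {4-[(3S)-3-(4-bromo-2,6-dimethoxyphenyl)-3-(4-methoxyphenyl)propyl]-3-methoxyphenoxy}triisopropylsilane
Conditions: MeI, K2CO3, acetone, 45 °C
Reagents that add atoms: iodomethane, CI
Why: Williamson O-methylation of the only free phenol restores the 2,6-dimethoxy pattern of ring B, while the other phenol oxygen stays masked as the hindered TIPS ether, which should not migrate under carbonate in acetone.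

Step 8
Reactants: 11 {4-[(3S)-3-(4-bromo-2,6-dimethoxyphenyl)-3-(4-methoxyphenyl)propyl]-3-methoxyphenoxy}triisopropylsilane; 12 tert-butyl(4-ethenylphenoxy)dimethylsilane
Product: 13 tert-butyl{4-[(E)-2-{3,5-dimethoxy-4-[(1S)-1-(4-methoxyphenyl)-3-{2-methoxy-4-[(triisopropylsilyl)oxy]phenyl}propyl]phenyl}ethenyl]phenoxy}dimethylsilane
Conditions: Pd(OAc)2 (5 mol%), P(o-tol)3 (12 mol%), Et3N, DMF, 100 °C
Reagents that add atoms: none
Why: Mizoroki–Heck reaction of an unhindered aryl bromide with a styrene, in which syn-insertion at the terminal carbon and syn-β-hydride elimination should give the E-stilbene, and the non-acidic benzhydryl C–H centre is not affected by triethylamine.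

Step 9
Reactants: 13 tert-butyl{4-[(E)-2-{3,5-dimethoxy-4-[(1S)-1-(4-methoxyphenyl)-3-{2-methoxy-4-[(triisopropylsilyl)oxy]phenyl}propyl]phenyl}ethenyl]phenoxy}dimethylsilane
Product: 14 4-[(E)-2-{4-[(1S)-3-(4-hydroxy-2-methoxyphenyl)-1-(4-methoxyphenyl)propyl]-3,5-dimethoxyphenyl}ethenyl]phenol
Conditions: TBAF (2.5 equiv), AcOH (2.5 equiv), THF, 0 °C to rt
Reagents that add atoms: none
Why: Fluoride-induced cleavage of both aryl silyl ethers in one operation, with acetic acid buffering to keep the phenoxide concentration low and so protect the electron-rich hydroxystilbene from oxidation.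

**Compound list**

1 | 4-bromo-2,6-dimethoxybenzaldehyde | COc1cc(Br)cc(OC)c1C=O | starting material
2 | 4-bromo-2-hydroxy-6-methoxybenzaldehyde | COc1cc(Br)cc(O)c1C=O | intermediate
3 | (4-methoxyphenyl)magnesium bromide | COc1ccc([Mg]Br)cc1 | starting material
4 | rac-5-bromo-2-[hydroxy(4-methoxyphenyl)methyl]-3-methoxyphenol (racemic) | COc1ccc(C(O)c2c(O)cc(Br)cc2OC)cc1 | intermediate
5 | 4-hydroxy-2-methoxybenzaldehyde | COc1cc(O)ccc1C=O | starting material
6 | 2-methoxy-4-[(triisopropylsilyl)oxy]benzaldehyde | COc1cc(O[Si](C(C)C)(C(C)C)C(C)C)ccc1C=O | intermediate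
7 | (4-ethenyl-3-methoxyphenoxy)triisopropylsilane | C=Cc1ccc(O[Si](C(C)C)(C(C)C)C(C)C)cc1OC | intermediate
8 | 3-bromo-5-methoxy-6-[(4-methoxyphenyl)methylidene]cyclohexa-2,4-dien-1-one (o-quinone methide, exocyclic alkene geometry not assigned) | COc1ccc(C=C2C(=O)C=C(Br)C=C2OC)cc1 | intermediate
9 | (2R,4S)-7-bromo-5-methoxy-4-(4-methoxyphenyl)-2-{2-methoxy-4-[(triisopropylsilyl)oxy]phenyl}-3,4-dihydro-2H-chromene (2,4-cis) | COc1ccc([C@@H]2C[C@H](c3ccc(O[Si](C(C)C)(C(C)C)C(C)C)cc3OC)Oc3cc(Br)cc(OC)c32)cc1 | intermediate
10 | 5-bromo-3-methoxy-2-[(1S)-1-(4-methoxyphenyl)-3-{2-methoxy-4-[(triisopropylsilyl)oxy]phenyl}propyl]phenol | COc1ccc([C@H](CCc2ccc(O[Si](C(C)C)(C(C)C)C(C)C)cc2OC)c2c(O)cc(Br)cc2OC)cc1 | intermediate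
11 | {4-[(3S)-3-(4-bromo-2,6-dimethoxyphenyl)-3-(4-methoxyphenyl)propyl]-3-methoxyphenoxy}triisopropylsilane | COc1ccc([C@H](CCc2ccc(O[Si](C(C)C)(C(C)C)C(C)C)cc2OC)c2c(OC)cc(Br)cc2OC)cc1 | intermediate
12 | tert-butyl(4-ethenylphenoxy)dimethylsilane | C=Cc1ccc(O[Si](C)(C)C(C)(C)C)cc1 | starting material
13 | tert-butyl{4-[(E)-2-{3,5-dimethoxy-4-[(1S)-1-(4-methoxyphenyl)-3-{2-methoxy-4-[(triisopropylsilyl)oxy]phenyl}propyl]phenyl}ethenyl]phenoxy}dimethylsilane | COc1ccc([C@H](CCc2ccc(O[Si](C(C)C)(C(C)C)C(C)C)cc2OC)c2c(OC)cc(/C=C/c3ccc(O[Si](C)(C)C(C)(C)C)cc3)cc2OC)cc1 | intermediate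
14 | 4-[(E)-2-{4-[(1S)-3-(4-hydroxy-2-methoxyphenyl)-1-(4-methoxyphenyl)propyl]-3,5-dimethoxyphenyl}ethenyl]phenol | COc1ccc([C@H](CCc2ccc(O)cc2OC)c2c(OC)cc(/C=C/c3ccc(O)cc3)cc2OC)cc1 | target

**Step count**

Total: 9 steps. Longest linear sequence: 7 steps (steps 1, 2, 5, 6, 7, 8, 9, from compound 1).

**Steps most likely to fail**

Step 5. The facial selectivity may erode, either through E/Z isomerism of the quinone methide (the methide aryl group clashes with the neighbouring methoxy group) or through an uncatalysed background cycloaddition. The acid may also start cationic oligomerisation of the styrene, or the quinone methide may alkylate the electron-rich ring of the styrene instead of its vinyl terminus. The fallback gives up the cycloaddition and sets the benzhydryl centre by C–aryl bond formation. It sets out from 1 and comes back to the route at 11. Commercial 1-(4-hydroxy-2-methoxyphenyl)ethanone would be silylated (TIPSCl, imidazole, DMF) to 1-{2-methoxy-4-[(triisopropylsilyl)oxy]phenyl}ethanone F1. Claisen–Schmidt condensation of 1 with this ketone (BF3·OEt2, dioxane, rt) should give (E)-3-(4-bromo-2,6-dimethoxyphenyl)-1-{2-methoxy-4-[(triisopropylsilyl)oxy]phenyl}prop-2-en-1-one F2. A rhodium(I)/BINAP-catalysed Hayashi–Miyaura 1,4-addition of 4-methoxyphenylboronic acid (dioxane/H2O, ligand enantiomer chosen for the S product) should give (S)-3-(4-bromo-2,6-dimethoxyphenyl)-3-(4-methoxyphenyl)-1-{2-methoxy-4-[(triisopropylsilyl)oxy]phenyl}propan-1-one F3. Ionic deoxygenation of this electron-rich aryl ketone (Et3SiH, TFA, CH2Cl2) should then give 11.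

Step 6. Protonation of the chroman may trigger cycloreversion to the quinone methide and the styrene, with loss of enantiomeric purity and reduction of the freed quinone methide. The benzylic cation may also close onto ring A to give an indane before hydride capture, or the silyl ether may be partly lost. The fallback replaces the cationic cleavage by hydrogenolysis, after the bromine has been traded for a group that survives hydrogen. It sets out from 9 and comes back at 13. Miyaura borylation of 9 (B2pin2, Pd(dppf)Cl2, KOAc, dioxane, 90 °C) should give (2R,4S)-5-methoxy-4-(4-methoxyphenyl)-2-{2-methoxy-4-[(triisopropylsilyl)oxy]phenyl}-7-(4,4,5,5-tetramethyl-1,3,2-dioxaborolan-2-yl)-3,4-dihydro-2H-chromene F4. Hydrogenolysis of its benzylic C2–O bond (H2, Pd/C, EtOAc) should give 3-methoxy-2-[(1S)-1-(4-methoxyphenyl)-3-{2-methoxy-4-[(triisopropylsilyl)oxy]phenyl}propyl]-5-(4,4,5,5-tetramethyl-1,3,2-dioxaborolan-2-yl)phenol F5. O-Methylation as in step 7 (MeI, K2CO3, acetone) should give {4-[(3S)-3-[2,6-dimethoxy-4-(4,4,5,5-tetramethyl-1,3,2-dioxaborolan-2-yl)phenyl]-3-(4-methoxyphenyl)propyl]-3-methoxyphenoxy}triisopropylsilane F6. An oxidative boron-Heck coupling of this boronate with 12 (Pd(OAc)2, 2,9-dimethyl-1,10-phenanthroline, O2, DMF, 50 °C) should then give 13.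

Step 8. Insertion of the electron-rich styrene may occur partly with the opposite regiochemistry (1,1-diarylethene formation). The catalyst may also decompose to palladium black before the aryl bromide is consumed, or the aryl silyl ethers may be cleaved in hot amine/DMF. The fallback builds the alkene by olefination instead of cross-coupling. It sets out from 11 and comes back at 13. Bromine–lithium exchange of 11 (n-BuLi, THF, −78 °C) and quenching with DMF should give 3,5-dimethoxy-4-[(1S)-1-(4-methoxyphenyl)-3-{2-methoxy-4-[(triisopropylsilyl)oxy]phenyl}propyl]benzaldehyde F7. Commercial diethyl (4-hydroxybenzyl)phosphonate would be silylated (TBSCl, imidazole, DMF) to diethyl {4-[(tert-butyldimethylsilyl)oxy]benzyl}phosphonate F8. Horner–Wadsworth–Emmons olefination of the aldehyde with the sodium salt of this phosphonate (NaH, THF, 0 °C to rt) should give the E-stilbene 13.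

**Further compounds**

F1 | step 5 | 1-{2-methoxy-4-[(triisopropylsilyl)oxy]phenyl}ethanone | CC(=O)c1ccc(O[Si](C(C)C)(C(C)C)C(C)C)cc1OC
F2 | step 5 | (E)-3-(4-bromo-2,6-dimethoxyphenyl)-1-{2-methoxy-4-[(triisopropylsilyl)oxy]phenyl}prop-2-en-1-one | COc1cc(Br)cc(OC)c1/C=C/C(=O)c1ccc(O[Si](C(C)C)(C(C)C)C(C)C)cc1OC
F3 | step 5 | (S)-3-(4-bromo-2,6-dimethoxyphenyl)-3-(4-methoxyphenyl)-1-{2-methoxy-4-[(triisopropylsilyl)oxy]phenyl}propan-1-one | COc1ccc([C@H](CC(=O)c2ccc(O[Si](C(C)C)(C(C)C)C(C)C)cc2OC)c2c(OC)cc(Br)cc2OC)cc1
F4 | step 6 | (2R,4S)-5-methoxy-4-(4-methoxyphenyl)-2-{2-methoxy-4-[(triisopropylsilyl)oxy]phenyl}-7-(4,4,5,5-tetramethyl-1,3,2-dioxaborolan-2-yl)-3,4-dihydro-2H-chromene | COc1ccc([C@@H]2C[C@H](c3ccc(O[Si](C(C)C)(C(C)C)C(C)C)cc3OC)Oc3cc(B4OC(C)(C)C(C)(C)O4)cc(OC)c32)cc1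
F5 | step 6 | 3-methoxy-2-[(1S)-1-(4-methoxyphenyl)-3-{2-methoxy-4-[(triisopropylsilyl)oxy]phenyl}propyl]-5-(4,4,5,5-tetramethyl-1,3,2-dioxaborolan-2-yl)phenol | COc1ccc([C@H](CCc2ccc(O[Si](C(C)C)(C(C)C)C(C)C)cc2OC)c2c(O)cc(B3OC(C)(C)C(C)(C)O3)cc2OC)cc1
F6 | step 6 | {4-[(3S)-3-[2,6-dimethoxy-4-(4,4,5,5-tetramethyl-1,3,2-dioxaborolan-2-yl)phenyl]-3-(4-methoxyphenyl)propyl]-3-methoxyphenoxy}triisopropylsilane | COc1ccc([C@H](CCc2ccc(O[Si](C(C)C)(C(C)C)C(C)C)cc2OC)c2c(OC)cc(B3OC(C)(C)C(C)(C)O3)cc2OC)cc1
F7 | step 8 | 3,5-dimethoxy-4-[(1S)-1-(4-methoxyphenyl)-3-{2-methoxy-4-[(triisopropylsilyl)oxy]phenyl}propyl]benzaldehyde | COc1ccc([C@H](CCc2ccc(O[Si](C(C)C)(C(C)C)C(C)C)cc2OC)c2c(OC)cc(C=O)cc2OC)cc1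
F8 | step 8 | diethyl {4-[(tert-butyldimethylsilyl)oxy]benzyl}phosphonate | CCOP(=O)(Cc1ccc(O[Si](C)(C)C(C)(C)C)cc1)OCC
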